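The butanolide ring (O–C7–C8–C17–C19) is disconnected at C7–C8 and C17–C19. Both bonds form in one intramolecular [2+2] cycloaddition of a ketene (C19=C7) with a silyl enol ether (C8=C17), held together by a temporary diisopropylsilylene bridge from O6 to O8. The step exploits the heteroatom-bearing C6–C7–C8 array: the enol-ether carbon becomes the C8 carbinol, the bridge fixes the C7/C8 ring fusion, O6 is later exchanged for chlorine, and Baeyer–Villiger oxygen insertion turns the cyclobutanone into the lactone. The precursor unites a ring-A methyl ketone with an alkynyl β-hydroxy acid; ethylene-mediated enyne/ring-closing metathesis finally closes the ten-membered ring.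

Key step: step 18

Remark: briarane locants of the target are used for all intermediates (ring A = C1, C10–C14; ten-membered ring = C1–C10; butanolide = O–C7–C8–C17–C19; C15, C16, C18, C20 = C1-methyl, exocyclic methylene, C17-methyl, C11-methyl). α is the ring-A face opposite the C1 methyl, and "as in the target" means the same spatial arrangement. Compounds 1, 3, 17 and 18 are taken to be commercial.

Step 1
Reactants: 1 pent-1-en-3-one
Product: 2 (Z)-triisopropyl(penta-1,3-dien-3-yloxy)silane
Conditions: iPr3SiOTf, Et3N, CH2Cl2, 0 °C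
Reagents that add atoms: triisopropylsilyl trifluoromethanesulfonate CC(C)[Si](OS(=O)(=O)C(F)(F)F)(C(C)C)C(C)C
Why: Soft enolisation and O-silylation of the enone (silyl enol ether formation) should give the 2-silyloxy diene, the Z enol ether placing the methyl trans to the vinyl group so that the s-cis conformer is accessible.

Step 2
Reactants: 2 (Z)-triisopropyl(penta-1,3-dien-3-yloxy)silane; 3 ethyl (E)-3-methyl-4-oxobut-2-enoate
Product: 4 ethyl (1S,6S)-6-formyl-2,6-dimethyl-3-(triisopropylsilyloxy)cyclohex-3-ene-1-carboxylate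
Conditions: (R)-B-(o-tolyl)oxazaborolidine of α,α-diphenylprolinol (20 mol%), Tf2NH (18 mol%), CH2Cl2, −78 → −40 °C
Reagents that add atoms: none
Why: Catalytic enantioselective Diels–Alder reaction (Corey oxazaborolidinium): the methyl-bearing diene terminus next to the silyloxy carbon (C11) bonds to the carbon β to the activated formyl group (C10), suprafacial addition to the E-alkene places formyl (C2) and ester (C9) trans across C1–C10, and the catalyst (chosen by its formyl C–H···O binding model; its antipode would give the enantiomer) should set C1 and C10, while C11 stays a mixture that is erased in step 6.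

Step 3
Reactants: 4 ethyl (1S,6S)-6-formyl-2,6-dimethyl-3-(triisopropylsilyloxy)cyclohex-3-ene-1-carboxylate
Product: 6 trans-fused vinyl lactone, via hydroxy ester 5 (not isolated)
Conditions: CH2=CHMgBr (1.1 equiv), THF, −78 °C; then 23 °C
Reagents that add atoms: vinylmagnesium bromide C=C[Mg]Br
Why: Felkin–Anh addition of the Grignard reagent to the neopentyl aldehyde (attack anti to the C1–C10 bond, past the C1 methyl) should set 2S, and on warming the magnesium alkoxide closes the trans-fused γ-lactone onto the C9 ester (5-exo-trig transesterification), which protects O2 and activates C9.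

Step 4
Reactants: 6 trans-fused vinyl lactone
Product: 7 enone lactone (C12=O, C13=C14)
Conditions: Pd(OAc)2 (10 mol%), O2 (1 atm), DMSO, 60 °C
Reagents that add atoms: none
Why: Saegusa–Ito oxidation of the silyl enol ether, in which the palladium enolate can only lose the C14 hydride, so the C13=C14 enone should form regiospecifically.

Step 5
Reactants: 7 enone lactone
Product: 8 allylic alcohol lactone
Conditions: NaBH4, CeCl3·7H2O, MeOH, −78 → 0 °C
Reagents that add atoms: none
Why: Luche 1,2-reduction of the enone in the presence of the lactone; the configurations at C11 and C12 are irrelevant because both centres become trigonal in step 6.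

Step 6
Reactants: 8 allylic alcohol lactone
Product: 9 cyclohexadiene lactone (C11=C12–C13=C14)
Conditions: Martin sulfurane Ph2S[OC(CF3)2Ph]2, CH2Cl2, 0 → 23 °C
Reagents that add atoms: none
Why: Sulfurane-mediated dehydration of the secondary allylic alcohol, for which C11–H is the only available β-hydrogen, so the conjugated 1,3-diene is the only elimination product expected.

Step 7
Reactants: 9 cyclohexadiene lactone
Product: 10 α-cis-diol lactone
Conditions: OsO4 (2 mol%), N-methylmorpholine N-oxide, acetone/H2O, 0 °C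
Reagents that add atoms: N-methylmorpholine N-oxide C[N+]1([O-])CCOCC1; water O
Why: Upjohn dihydroxylation, in which OsO4 should add suprafacially to the more electron-rich trisubstituted C11=C12 bond from the face opposite the pseudo-axial C1 methyl of the trans-fused bicycle, giving the α-cis-diol (C11 tertiary, C12 secondary).

Step 8
Reactants: 10 α-cis-diol lactone
Product: 11 epoxy diol lactone
Conditions: VO(acac)2 (5 mol%), t-BuOOH, CH2Cl2, 0 → 23 °C
Reagents that add atoms: tert-butyl hydroperoxide CC(C)(C)OO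
Why: Vanadium-catalysed hydroxyl-directed epoxidation, in which the allylic C12–OH delivers the peroxide syn, so the 13,14-epoxide should form on the α face cis to O12 while the vinyl group, which has no free hydroxyl, is left alone.

Step 9
Reactants: 11 epoxy diol lactone
Product: 12 bis(triethylsilyl) ether lactone
Conditions: Et3SiOTf, 2,6-lutidine, CH2Cl2, −78 → 0 °C
Reagents that add atoms: triethylsilyl trifluoromethanesulfonate CC[Si](CC)(CC)OS(=O)(=O)C(F)(F)F
Why: Silyl triflate silylation protects both the secondary C12 and the tertiary C11 hydroxyl without touching any stereocentre.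

Step 10
Reactants: 12 bis(triethylsilyl) ether lactone
Product: 13 hydroxy ketone (C2–OH free, C9 ketone bearing the 1-ethoxyvinyl group)
Conditions: CH2=C(OEt)Li (from ethyl vinyl ether, t-BuLi, THF, −78 → 0 °C), CeCl3, THF, −78 °C; H2O
Reagents that add atoms: 1-ethoxyvinyllithium [Li]C(=C)OCC
Why: Acyl substitution of the lactone by the acyl-anion equivalent, where the tetrahedral hemiketal alkoxide persists at −78 °C so that a single addition is expected, and the cerium additive suppresses enolisation at C10.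

Step 11
Reactants: 13 hydroxy ketone
Product: 14 (9S)-diol enol ether
Conditions: (S)-Me-CBS (0.5 equiv), catecholborane, toluene, −78 → −40 °C
Reagents that add atoms: none
Why: Corey–Bakshi–Shibata reduction under reagent control, with the ring carbon C10 as the large and the 1-ethoxyvinyl group as the small ketone substituent, so the (S)-oxazaborolidine should deliver hydride to give 9S; catecholborane does not hydroborate the alkenes at this temperature.

Step 12
Reactants: 14 (9S)-diol enol ether
Product: 16 tetrakis(triethylsilyl) methyl ketone, via silylated enol ether 15 (not isolated)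
Conditions: Et3SiOTf, 2,6-lutidine, CH2Cl2, −78 °C; then 5% aq. oxalic acid, THF, 0 °C
Reagents that add atoms: triethylsilyl trifluoromethanesulfonate CC[Si](CC)(CC)OS(=O)(=O)C(F)(F)F; water O
Why: Silylation of the C2 and C9 hydroxyls followed by mild acid hydrolysis of the ethyl enol ether in the work-up should unmask the methyl ketone (C8=O, C17H3) without epimerising C9.

Step 13
Reactants: 17 allyl acetate; 18 3-(trimethylsilyl)prop-2-ynal
Product: 19 allyl 3-hydroxy-5-(trimethylsilyl)pent-4-ynoate (racemic)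
Conditions: LiN(iPr)2, THF, −78 °C; then 18
Reagents that add atoms: none
Why: Lithium ester-enolate aldol addition to the ynal, whose racemic carbinol centre is removed in step 14.

Step 14
Reactants: 19 allyl 3-hydroxy-5-(trimethylsilyl)pent-4-ynoate
Product: 20 allyl 3-oxo-5-(trimethylsilyl)pent-4-ynoate
Conditions: Dess–Martin periodinane, NaHCO3, CH2Cl2, 0 °C
Reagents that add atoms: none
Why: Dess–Martin oxidation of the propargylic alcohol to the alkynyl β-keto ester under buffered, non-basic conditions.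

Step 15
Reactants: 20 allyl 3-oxo-5-(trimethylsilyl)pent-4-ynoate
Product: 21 allyl (3R)-3-hydroxy-5-(trimethylsilyl)pent-4-ynoate
Conditions: RuCl[(R,R)-TsDPEN](p-cymene) (1 mol%), HCO2H/Et3N (5:2), CH2Cl2, 23 °C
Reagents that add atoms: none
Why: Noyori asymmetric transfer hydrogenation of an alkynyl ketone, in which the alkynyl group is the directing unsaturated substituent, so the (R,R)-catalyst should give the (R)-propargylic alcohol (C6).

Step 16
Reactants: 16 tetrakis(triethylsilyl) methyl ketone; 21 allyl (3R)-3-hydroxy-5-(trimethylsilyl)pent-4-ynoate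
Product: 23 mixed silaketal allyl ester, via chlorosilyl enol ether 22 (not isolated)
Conditions: LiN(SiMe3)2, THF, −78 °C; iPr2SiCl2 (5 equiv), −78 → 0 °C; evaporate; then 21, imidazole, CH2Cl2, 23 °C
Reagents that add atoms: dichlorodiisopropylsilane CC(C)[Si](Cl)(Cl)C(C)C
Why: Kinetic deprotonation at the methyl group (C17) and O-silylation of the enolate by excess dichlorosilane, then silyl ether formation with the alcohol of 21 at the remaining Si–Cl bond, should give the unsymmetrical silaketal that ties O8 to O6.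

Step 17
Reactants: 23 mixed silaketal allyl ester
Product: 24 silaketal carboxylic acid
Conditions: Pd(PPh3)4 (5 mol%), HCO2H, Et3N, THF, 23 °C
Reagents that add atoms: none
Why: Tsuji–Trost deallylation with formate as hydride donor frees the acid as its triethylammonium salt under near-neutral conditions that the silyl enol ether, the silyl ethers and the epoxide should survive.

Step 18
Reactants: 24 silaketal carboxylic acid
Product: 27 cyclobutanone fused to the siladioxane, via acyloxypyridinium salt 25 (not isolated), via tethered ketene 26 (not isolated)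
Conditions: 2-chloro-1-methylpyridinium iodide, Et3N, toluene (0.002 M, slow addition), 90 °C
Reagents that add atoms: none
Why: Proposed new method: the carboxylate is activated as the 2-acyloxypyridinium salt and triethylamine eliminates it to the monoalkylketene C7H=C19=O; the electron-rich terminal carbon C17 of the silyl enol ether attacks the ketene carbon C19 and the resulting enolate carbon C7 closes onto the oxocarbenium carbon C8 (asynchronous [2+2]), so the C17–C19 and C7–C8 bonds form in one operation. The closest known reactions are the intramolecular ketene–alkene [2+2] cycloaddition (Snider, Brady) and the intermolecular cycloaddition of ketenes to silyl enol ethers giving 3-silyloxycyclobutanones; new here is a tether that runs through the enol silicon atom. Two rings close: the cyclobutanone by the formal [2+2] process and the six-membered 1,3-dioxa-2-silacyclohexane by the C7–C8 bond in a chair-like, necessarily cis-fused arrangement. This cis fusion puts C6 (on C7) and O8 (on C8) on the same face, which is the C7/C8 relationship of the lactone; the absolute sense should come from the C6 stereocentre, whose hydrogen lies in the ketene plane (allylic strain) with the alkynyl group pseudo-equatorial, so that H6 and H7 end up trans. C17 is not yet stereogenic. The step needs regioselectivity (C19 to C17, C7 to C8), secured by the polarity of both partners and the four-atom tether, and chemoselectivity against ketene dimerisation and the remote vinyl and alkynyl groups, secured by high dilution and their low reactivity toward ketenes.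

Step 19
Reactants: 27 cyclobutanone fused to the siladioxane
Product: 28 γ-lactone fused to the siladioxane
Conditions: mCPBA, NaHCO3, CH2Cl2, 0 °C
Reagents that add atoms: 3-chloroperoxybenzoic acid OOC(=O)c1cccc(Cl)c1
Why: Baeyer–Villiger oxidation, in which the strained cyclobutanone should react far faster than the alkenes and the secondary C7 migrates in preference to the primary C17 with retention, inserting oxygen between C19 and C7.

Step 20
Reactants: 28 γ-lactone fused to the siladioxane
Product: 29 17-methyl lactone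
Conditions: LiN(SiMe3)2, THF, −78 °C; MeI, −78 → −40 °C
Reagents that add atoms: iodomethane CI
Why: Lactone enolate alkylation, in which methyl iodide should approach C17 anti to the bulky C9 substituent on the neighbouring C8, i.e. cis to O8 (17R), and the low temperature limits β-elimination of the silyloxy group.

Step 21
Reactants: 29 17-methyl lactone
Product: 30 hexaol with terminal alkyne
Conditions: Bu4NF, AcOH, THF, 0 → 40 °C
Reagents that add atoms: none
Why: Fluoride-mediated cleavage of all Si–O bonds and of the alkynyl C–Si bond, buffered with acetic acid so that retro-aldol cleavage, Payne rearrangement and translactonisation are not expected.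

Step 22
Reactants: 30 hexaol with terminal alkyne
Product: 31 (6R)-propargylic tosylate
Conditions: Zn(OTs)2, PPh3, DIAD, toluene, 23 °C
Reagents that add atoms: zinc p-toluenesulfonate Cc1ccc(cc1)S(=O)(=O)[O-].Cc1ccc(cc1)S(=O)(=O)[O-].[Zn+2]
Why: Mitsunobu reaction with tosylate as nucleophile, in which only the unhindered propargylic C6–OH should be activated (the C2, C9 and C12 hydroxyls are neopentyl-like, those at C8 and C11 tertiary) and tosylate displaces with inversion.

Step 23
Reactants: 31 (6R)-propargylic tosylate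
Product: 32 (6S)-propargylic chloride
Conditions: LiCl, DMF, 40 °C
Reagents that add atoms: lithium chloride [Li+].[Cl-]
Why: SN2 displacement of the propargylic tosylate by chloride with a second inversion, so chlorine should take the position the tether oxygen had at C6 (net retention).

Step 24
Reactants: 32 (6S)-propargylic chloride
Product: 33 2,9,12-triacetate
Conditions: Ac2O, pyridine, DMAP (cat.), CH2Cl2, 0 → 23 °C
Reagents that add atoms: acetic anhydride CC(=O)OC(C)=O
Why: Acylation of the three secondary hydroxyls (C2, C9, C12), while the hindered tertiary C8 and C11 hydroxyls should stay free under these conditions.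

Step 25
Reactants: 33 2,9,12-triacetate
Product: 35 CNP0331168.1, via triene 34 (not isolated)
Conditions: second-generation Grubbs catalyst RuCl2(=CHPh)(H2IMes)(PCy3) (15 mol%), ethylene (1 atm), CH2Cl2, 23 °C; then Ar purge, toluene (0.001 M), 80 °C
Reagents that add atoms: ethylene C=C
Why: Tandem enyne cross-metathesis with ethylene (Mori conditions) should turn the alkyne into the 2-substituted butadiene (C5=C16H2, C4H=CH2), after which ring-closing metathesis between the C4 and C3 vinyl groups closes the ten-membered ring, where ring strain allows only the Z C3=C4 alkene and the 1,1-disubstituted C5=C16 bond is inert.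

Compound list
1 | pent-1-en-3-one (ethyl vinyl ketone) | C=CC(=O)CC | starting material
2 | (Z)-triisopropyl(penta-1,3-dien-3-yloxy)silane | C=C/C(=C/C)O[Si](C(C)C)(C(C)C)C(C)C | intermediate
3 | ethyl (E)-3-methyl-4-oxobut-2-enoate | CCOC(=O)/C=C(\C)C=O | starting material
4 | ethyl (1S,6S)-6-formyl-2,6-dimethyl-3-(triisopropylsilyloxy)cyclohex-3-ene-1-carboxylate (C2-methyl epimers; ring C1 = C10, ring C6 = C1, formyl = C2, ester = C9) | O=C[C@@]1(C)CC=C(O[Si](C(C)C)(C(C)C)C(C)C)C(C)[C@@H]1C(=O)OCC | intermediate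
5 | ethyl (1S,6S)-6-[(1S)-1-hydroxyprop-2-en-1-yl]-2,6-dimethyl-3-(triisopropylsilyloxy)cyclohex-3-ene-1-carboxylate | C=C[C@H](O)[C@@]1(C)CC=C(O[Si](C(C)C)(C(C)C)C(C)C)C(C)[C@@H]1C(=O)OCC | intermediate
6 | (3S,3aS,7aS)-3-ethenyl-3a,7-dimethyl-6-(triisopropylsilyloxy)-3a,4,7,7a-tetrahydro-2-benzofuran-1(3H)-one (trans-fused C2–O–C9 lactone; C11 epimers) | C=C[C@@H]1OC(=O)[C@H]2C(C)C(O[Si](C(C)C)(C(C)C)C(C)C)=CC[C@]12C | intermediate
7 | (3S,3aS,7aS)-3-ethenyl-3a,7-dimethyl-3a,7a-dihydro-2-benzofuran-1,6(3H,7H)-dione (C12 ketone, C13=C14; C11 epimers) | C=C[C@@H]1OC(=O)[C@H]2C(C)C(=O)C=C[C@]12C | intermediate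
8 | (3S,3aS,7aS)-3-ethenyl-6-hydroxy-3a,7-dimethyl-3a,6,7,7a-tetrahydro-2-benzofuran-1(3H)-one (C11 and C12 epimers) | C=C[C@@H]1OC(=O)[C@H]2C(C)C(O)C=C[C@]12C | intermediate
9 | (3S,3aS,7aS)-3-ethenyl-3a,7-dimethyl-3a,7a-dihydro-2-benzofuran-1(3H)-one (diene C11=C12–C13=C14) | C=C[C@@H]1OC(=O)[C@H]2C(C)=CC=C[C@]12C | intermediate
10 | diol lactone: 9 with C11=C12 cis-dihydroxylated on the α face (C11: OH α, CH3 β; C12: OH α) | C=C[C@@H]1OC(=O)[C@H]2[C@](C)(O)[C@H](O)C=C[C@]12C | intermediate
11 | epoxy diol lactone: 10 with the 13,14-epoxide on the α face, cis to O12 | C=C[C@@H]1OC(=O)[C@H]2[C@](C)(O)[C@H](O)[C@@H]3O[C@@H]3[C@]12C | intermediate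
12 | O11,O12-bis(triethylsilyl) ether of 11 | C=C[C@@H]1OC(=O)[C@H]2[C@](C)(O[Si](CC)(CC)CC)[C@H](O[Si](CC)(CC)CC)[C@@H]3O[C@@H]3[C@]12C | intermediate
13 | hydroxy ketone: ring A of 12 with free (2S)-vinyl carbinol on C1 and a 2-ethoxyprop-2-enoyl group on C10 (C9=O, C8(OEt)=C17H2); in equilibrium with its cyclic hemiketal | C=C[C@H](O)[C@@]2(C)[C@H]3O[C@H]3[C@@H](O[Si](CC)(CC)CC)[C@@](C)(O[Si](CC)(CC)CC)[C@@H]2C(=O)C(=C)OCC | intermediate
14 | (9S)-diol enol ether: 13 with the C9 ketone reduced | C=C[C@H](O)[C@@]2(C)[C@H]3O[C@H]3[C@@H](O[Si](CC)(CC)CC)[C@@](C)(O[Si](CC)(CC)CC)[C@@H]2[C@H](O)C(=C)OCC | intermediate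
15 | O2,O9,O11,O12-tetrakis(triethylsilyl) ether of 14 (ethyl enol ether intact) | C=C[C@H](O[Si](CC)(CC)CC)[C@@]2(C)[C@H]3O[C@H]3[C@@H](O[Si](CC)(CC)CC)[C@@](C)(O[Si](CC)(CC)CC)[C@@H]2[C@H](O[Si](CC)(CC)CC)C(=C)OCC | intermediate
16 | ring-A methyl ketone: C9(OSiEt3)–C8(=O)–C17H3, triethylsilyl ethers at O2, O11, O12, 13,14-epoxide; C1, C2, C9–C14 as in the target | C=C[C@H](O[Si](CC)(CC)CC)[C@@]2(C)[C@H]3O[C@H]3[C@@H](O[Si](CC)(CC)CC)[C@@](C)(O[Si](CC)(CC)CC)[C@@H]2[C@H](O[Si](CC)(CC)CC)C(C)=O | intermediate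
17 | allyl acetate | CC(=O)OCC=C | starting material
18 | 3-(trimethylsilyl)prop-2-ynal | C[Si](C)(C)C#CC=O | starting material
19 | allyl 3-hydroxy-5-(trimethylsilyl)pent-4-ynoate (racemic) | C=CCOC(=O)CC(O)C#C[Si](C)(C)C | intermediate
20 | allyl 3-oxo-5-(trimethylsilyl)pent-4-ynoate | C=CCOC(=O)CC(=O)C#C[Si](C)(C)C | intermediate
21 | allyl (3R)-3-hydroxy-5-(trimethylsilyl)pent-4-ynoate (carbinol = C6, CH2 = C7, ester carbon = C19, alkyne = C5≡C4) | C=CCOC(=O)C[C@@H](O)C#C[Si](C)(C)C | intermediate
22 | chloro(diisopropyl)silyl enol ether of 16 (C8(OSi(iPr)2Cl)=C17H2) | C=C[C@H](O[Si](CC)(CC)CC)[C@@]2(C)[C@H]3O[C@H]3[C@@H](O[Si](CC)(CC)CC)[C@@](C)(O[Si](CC)(CC)CC)[C@@H]2[C@H](O[Si](CC)(CC)CC)C(=C)O[Si](Cl)(C(C)C)C(C)C | intermediate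
23 | mixed silaketal allyl ester: diisopropylsilylene joining enol oxygen O8 of 16 and O6 of 21 | C=C[C@H](O[Si](CC)(CC)CC)[C@@]2(C)[C@H]3O[C@H]3[C@@H](O[Si](CC)(CC)CC)[C@@](C)(O[Si](CC)(CC)CC)[C@@H]2[C@H](O[Si](CC)(CC)CC)C(=C)O[Si](C(C)C)(C(C)C)O[C@H](CC(=O)OCC=C)C#C[Si](C)(C)C | intermediate
24 | silaketal carboxylic acid (C19OOH) | C=C[C@H](O[Si](CC)(CC)CC)[C@@]2(C)[C@H]3O[C@H]3[C@@H](O[Si](CC)(CC)CC)[C@@](C)(O[Si](CC)(CC)CC)[C@@H]2[C@H](O[Si](CC)(CC)CC)C(=C)O[Si](C(C)C)(C(C)C)O[C@H](CC(=O)O)C#C[Si](C)(C)C | intermediate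
25 | 2-acyloxy-1-methylpyridinium iodide of 24 | C=C[C@H](O[Si](CC)(CC)CC)[C@@]2(C)[C@H]3O[C@H]3[C@@H](O[Si](CC)(CC)CC)[C@@](C)(O[Si](CC)(CC)CC)[C@@H]2[C@H](O[Si](CC)(CC)CC)C(=C)O[Si](C(C)C)(C(C)C)O[C@H](CC(=O)Oc1cccc[n+]1C)C#C[Si](C)(C)C.[I-] | intermediate
26 | tethered ketene (C7H=C19=O) | C=C[C@H](O[Si](CC)(CC)CC)[C@@]2(C)[C@H]3O[C@H]3[C@@H](O[Si](CC)(CC)CC)[C@@](C)(O[Si](CC)(CC)CC)[C@@H]2[C@H](O[Si](CC)(CC)CC)C(=C)O[Si](C(C)C)(C(C)C)O[C@H](C=C=O)C#C[Si](C)(C)C | intermediate
27 | cyclobutanone (C7–C8–C17–C19) cis-fused to the 2,2-diisopropyl-1,3-dioxa-2-silacyclohexane (O6–Si–O8); alkynyl on C6 equatorial, H6 and H7 trans; C7 and C8 as in the target | C=C[C@H](O[Si](CC)(CC)CC)[C@@]2(C)[C@H]3O[C@H]3[C@@H](O[Si](CC)(CC)CC)[C@@](C)(O[Si](CC)(CC)CC)[C@@H]2[C@H](O[Si](CC)(CC)CC)[C@]45CC(=O)[C@H]4[C@H](C#C[Si](C)(C)C)O[Si](C(C)C)(C(C)C)O5 | intermediate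
28 | γ-lactone (O–C7–C8–C17H2–C19=O) fused to the siladioxane | C=C[C@H](O[Si](CC)(CC)CC)[C@@]2(C)[C@H]3O[C@H]3[C@@H](O[Si](CC)(CC)CC)[C@@](C)(O[Si](CC)(CC)CC)[C@@H]2[C@H](O[Si](CC)(CC)CC)[C@]45CC(=O)O[C@H]4[C@H](C#C[Si](C)(C)C)O[Si](C(C)C)(C(C)C)O5 | intermediate
29 | 17-methyl lactone (17R, methyl cis to O8) | C=C[C@H](O[Si](CC)(CC)CC)[C@@]2(C)[C@H]3O[C@H]3[C@@H](O[Si](CC)(CC)CC)[C@@](C)(O[Si](CC)(CC)CC)[C@@H]2[C@H](O[Si](CC)(CC)CC)[C@]45[C@@H](C)C(=O)O[C@H]4[C@H](C#C[Si](C)(C)C)O[Si](C(C)C)(C(C)C)O5 | intermediate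
30 | hexaol: free hydroxyls at C2, C6 (6S), C8, C9, C11, C12; terminal alkyne C5≡C4H; lactone and epoxide as in the target | C=C[C@H](O)[C@@]2(C)[C@H]3O[C@H]3[C@@H](O)[C@@](C)(O)[C@@H]2[C@H](O)[C@]4(O)[C@@H](C)C(=O)O[C@H]4[C@@H](O)C#C | intermediate
31 | (6R)-propargylic p-toluenesulfonate of 30 | C=C[C@H](O)[C@@]2(C)[C@H]3O[C@H]3[C@@H](O)[C@@](C)(O)[C@@H]2[C@H](O)[C@]4(O)[C@@H](C)C(=O)O[C@H]4[C@H](OS(=O)(=O)c1ccc(C)cc1)C#C | intermediate
32 | (6S)-propargylic chloride pentaol | C=C[C@H](O)[C@@]2(C)[C@H]3O[C@H]3[C@@H](O)[C@@](C)(O)[C@@H]2[C@H](O)[C@]4(O)[C@@H](C)C(=O)O[C@H]4[C@@H](Cl)C#C | intermediate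
33 | 2,9,12-triacetate of 32 (C8–OH and C11–OH free) | C=C[C@H](OC(C)=O)[C@@]2(C)[C@H]3O[C@H]3[C@@H](OC(C)=O)[C@@](C)(O)[C@@H]2[C@H](OC(C)=O)[C@]4(O)[C@@H](C)C(=O)O[C@H]4[C@@H](Cl)C#C | intermediate
34 | triene: 33 with the alkyne converted into the buta-1,3-dien-2-yl group (C5=C16H2, C4H=CH2) | C=C[C@H](OC(C)=O)[C@@]2(C)[C@H]3O[C@H]3[C@@H](OC(C)=O)[C@@](C)(O)[C@@H]2[C@H](OC(C)=O)[C@]4(O)[C@@H](C)C(=O)O[C@H]4[C@@H](Cl)C(=C)C=C | intermediate
35 | CNP0331168.1 (1S,2S,3Z,6S,7R,8R,9S,10S,11S,12R,13R,14R,17R) | C=C1/C=C\[C@H](OC(C)=O)[C@@]2(C)[C@H]3O[C@H]3[C@@H](OC(C)=O)[C@@](C)(O)[C@@H]2[C@H](OC(C)=O)[C@]2(O)[C@@H](C)C(=O)O[C@H]2[C@H]1Cl | target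

Total step count: 25. Longest linear sequence: 22 steps (steps 1–12, then 16–25); the second fragment takes 3 steps (13–15).

Steps most likely to fail

1. Step 18 (tethered ketene cycloaddition). The ketene may oligomerise, the enol silyl group may be transferred to the carboxylate before the ketene forms, or the enol-ether face may be discriminated poorly. The fallback makes the same two bonds by the known intermolecular ketene–silyl enol ether cycloaddition, setting out from 16 and 21. Ketone 16 is converted (LiN(SiMe3)2, Me3SiCl, THF, −78 °C) into trimethylsilyl enol ether F1. Alcohol 21 is silylated (Et3SiOTf, 2,6-lutidine) to triethylsilyl ether F2 and deallylated (Pd(PPh3)4, HCO2H, Et3N) to acid F3. The ketene generated from F3 (2-chloro-1-methylpyridinium iodide, Et3N, toluene, 80 °C) is trapped with excess F1 to give cyclobutanone F4, which is separated from its diastereomers. Baeyer–Villiger oxidation (mCPBA, NaHCO3) then gives lactone F5, enolate methylation (LiN(SiMe3)2, MeI) gives methyl lactone F6, and desilylation (Bu4NF, AcOH) returns to the route at 30.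

2. Step 25 (tandem enyne/ring-closing metathesis). The ruthenium alkylidene formed at the diene terminus may engage the hindered vinyl group next to the C2 acetate too slowly, so that oligomerisation and catalyst decay win. The fallback moves the ring closure ahead of the acetylation, so that the free allylic C2 hydroxyl assists metathesis at that alkene. Setting out from 32, the same ethylene-mediated sequence is run on the unprotected pentaol to give, through triene F7, macrocyclic pentaol F8. Acetylation of the three secondary hydroxyls (Ac2O, pyridine, DMAP) then comes back to the route at 35.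

3. Step 22 (site-selective Mitsunobu tosylation). Capture of the oxyphosphonium ion by the weakly nucleophilic sulfonate may be slow, which would allow elimination at the propargylic position or activation of a second hydroxyl. The fallback uses a carboxylate Mitsunobu inversion that also serves as temporary protection of O6. Setting out from 30, Mitsunobu reaction with chloroacetic acid (PPh3, DIAD) gives inverted chloroacetate F9, and acetylation (Ac2O, pyridine, DMAP) gives triacetate F10. Selective removal of the chloroacetate (thiourea, NaHCO3, EtOH) gives alcohol F11, and Appel chlorination with inversion (PPh3, CCl4) comes back to the route at 33.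

Further compounds
F1 | step 18 | trimethylsilyl enol ether of 16 | C=C[C@H](O[Si](CC)(CC)CC)[C@@]2(C)[C@H]3O[C@H]3[C@@H](O[Si](CC)(CC)CC)[C@@](C)(O[Si](CC)(CC)CC)[C@@H]2[C@H](O[Si](CC)(CC)CC)C(=C)O[Si](C)(C)C
F2 | step 18 | allyl (3R)-3-(triethylsilyloxy)-5-(trimethylsilyl)pent-4-ynoate | C=CCOC(=O)C[C@@H](O[Si](CC)(CC)CC)C#C[Si](C)(C)C
F3 | step 18 | (3R)-3-(triethylsilyloxy)-5-(trimethylsilyl)pent-4-ynoic acid | OC(=O)C[C@@H](O[Si](CC)(CC)CC)C#C[Si](C)(C)C
F4 | step 18 | untethered cyclobutanone (O8 trimethylsilyl, O6 triethylsilyl; C6, C7, C8 as in 27) | C=C[C@H](O[Si](CC)(CC)CC)[C@@]2(C)[C@H]3O[C@H]3[C@@H](O[Si](CC)(CC)CC)[C@@](C)(O[Si](CC)(CC)CC)[C@@H]2[C@H](O[Si](CC)(CC)CC)[C@]4(O[Si](C)(C)C)CC(=O)[C@H]4[C@@H](O[Si](CC)(CC)CC)C#C[Si](C)(C)C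
F5 | step 18 | untethered γ-lactone | C=C[C@H](O[Si](CC)(CC)CC)[C@@]2(C)[C@H]3O[C@H]3[C@@H](O[Si](CC)(CC)CC)[C@@](C)(O[Si](CC)(CC)CC)[C@@H]2[C@H](O[Si](CC)(CC)CC)[C@]4(O[Si](C)(C)C)CC(=O)O[C@H]4[C@@H](O[Si](CC)(CC)CC)C#C[Si](C)(C)C
F6 | step 18 | untethered 17-methyl lactone | C=C[C@H](O[Si](CC)(CC)CC)[C@@]2(C)[C@H]3O[C@H]3[C@@H](O[Si](CC)(CC)CC)[C@@](C)(O[Si](CC)(CC)CC)[C@@H]2[C@H](O[Si](CC)(CC)CC)[C@]4(O[Si](C)(C)C)[C@@H](C)C(=O)O[C@H]4[C@@H](O[Si](CC)(CC)CC)C#C[Si](C)(C)C
F7 | step 25 | triene pentaol (32 with the alkyne converted into the buta-1,3-dien-2-yl group) | C=C[C@H](O)[C@@]2(C)[C@H]3O[C@H]3[C@@H](O)[C@@](C)(O)[C@@H]2[C@H](O)[C@]4(O)[C@@H](C)C(=O)O[C@H]4[C@@H](Cl)C(=C)C=C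
F8 | step 25 | macrocyclic pentaol (35 without the three acetyl groups) | C=C1/C=C\[C@H](O)[C@@]2(C)[C@H]3O[C@H]3[C@@H](O)[C@@](C)(O)[C@@H]2[C@H](O)[C@]2(O)[C@@H](C)C(=O)O[C@H]2[C@H]1Cl
F9 | step 22 | (6R)-chloroacetate of the pentaol | C=C[C@H](O)[C@@]2(C)[C@H]3O[C@H]3[C@@H](O)[C@@](C)(O)[C@@H]2[C@H](O)[C@]4(O)[C@@H](C)C(=O)O[C@H]4[C@H](OC(=O)CCl)C#C
F10 | step 22 | (6R)-chloroacetate 2,9,12-triacetate | C=C[C@H](OC(C)=O)[C@@]2(C)[C@H]3O[C@H]3[C@@H](OC(C)=O)[C@@](C)(O)[C@@H]2[C@H](OC(C)=O)[C@]4(O)[C@@H](C)C(=O)O[C@H]4[C@H](OC(=O)CCl)C#C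
F11 | step 22 | (6R)-alcohol 2,9,12-triacetate | C=C[C@H](OC(C)=O)[C@@]2(C)[C@H]3O[C@H]3[C@@H](OC(C)=O)[C@@](C)(O)[C@@H]2[C@H](OC(C)=O)[C@]4(O)[C@@H](C)C(=O)O[C@H]4[C@H](O)C#C
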